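**Plan**

1. Retrosynthesis: after removal of the C8 ester and the protecting groups, the C5–C10 bond is cut by a retro-Cope step. This re-joins the vinyl terminus C2 to the propenyl CH2 C3 (a bond absent from the target) and opens the cyclohexane to an (E,E)-cyclodeca-1(10),4-diene. The C7–C8 bond is then cut by retro-allylation to an acyclic ω-formyl 2-(bromomethyl)enoate.
2. Enabling feature: the six-membered ring is a trans-1,2-dialkenylcyclohexane (vinyl on C10, 3-hydroxyprop-1-en-2-yl on C5), the Cope retron of a ten-membered 1,5-diene. C8–O/C7–C11(=C13)CO2H is a homoallylic alcohol, the retron of a 2-carboxyallyl-metal addition to an aldehyde.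
3. Forward: the chain is grown linearly from but-3-yn-1-ol (C8, C9, C10, C1) by carboalumination/oxirane opening (C14, C2, C3), carbomagnesiation of propargyl alcohol (C4, C5, C15), formylation (C6), propiolate addition (C7, C11, C12) and hydroxymethylation (C13). In one step the ten-membered ring is closed at C7–C8 and contracted to the six-membered ring at C5–C10; C8 acylation and global deprotection finish the route.
4. Stereochemistry: C6 comes from a catalytic asymmetric alkynylation. C7 and C8 come from the macrocyclic allylation (1,3-allylic strain about C6), C5 and C10 from the chair Cope rearrangement of the E,E-diene. The two alkene geometries come from syn-carboalumination and anti-carbomagnesiation.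

Key step: step 14

Remark: locants C1–C15 in the text are elemane/germacrane locants (C10 quaternary with methyl C14 and vinyl C1=C2; C5 carries C4(=C3)C15; C6 hydroxyl; C7 carries C11(=C13)C12; C8 acyloxy; C9 methylene). Systematic names keep their own chain locants. PMB = 4-methoxybenzyl, TBS = tert-butyldimethylsilyl, TMSE = 2-(trimethylsilyl)ethyl.

Assumption: (S,S)-ProPhenol, 2,6-bis{[(2S)-2-(hydroxydiphenylmethyl)pyrrolidin-1-yl]methyl}-4-methylphenol, is taken to deliver the (4R)-carbinol 19; if the facial sense is the reverse, its antipode is used.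

**Route**

Step 1
Reactants: 1 but-3-yn-1-ol
Product: 2 1-[(but-3-yn-1-yloxy)methyl]-4-methoxybenzene
Conditions: NaH, PMBCl, TBAI (cat.), THF/DMF, 0 → 25 °C
Reagents that add atoms: 4-methoxybenzyl chloride COc1ccc(CCl)cc1
Why: Williamson etherification of the primary alkoxide masks the C8 oxygen as an ether that survives the organometallic steps and can be removed oxidatively.

Step 2
Reactants: 2 1-[(but-3-yn-1-yloxy)methyl]-4-methoxybenzene; 3 oxirane
Product: 6 (3E)-4-methyl-6-(PMB-oxy)hex-3-en-1-ol, via alkenylalane 4 (not isolated), via lithium alkenylalanate 5 (not isolated)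
Conditions: AlMe3, Cp2ZrCl2 (cat.), CH2Cl2, 0 → 25 °C; n-BuLi, THF, −78 °C; oxirane, −78 → 25 °C
Reagents that add atoms: trimethylaluminium C[Al](C)C
Why: Zirconium-catalysed syn-carboalumination (Negishi) puts methyl on the internal and aluminium on the terminal alkyne carbon, and the derived alanate opens oxirane with retention, so that C1=C10 is formed E (C9 trans to C2).

Step 3
Reactants: 6 (3E)-4-methyl-6-(PMB-oxy)hex-3-en-1-ol
Product: 7 1-({[(3E)-6-bromo-3-methylhex-3-en-1-yl]oxy}methyl)-4-methoxybenzene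
Conditions: CBr4, PPh3, CH2Cl2, 0 °C
Reagents that add atoms: carbon tetrabromide BrC(Br)(Br)Br
Why: Appel bromination of the primary homoallylic alcohol proceeds by SN2 displacement of the alkoxyphosphonium ion without touching the alkene or the PMB ether.

Step 4
Reactants: 7 1-({[(3E)-6-bromo-3-methylhex-3-en-1-yl]oxy}methyl)-4-methoxybenzene; 8 prop-2-yn-1-ol
Product: 11 (2Z)-3-iodo-2-[(3E)-4-methyl-6-(PMB-oxy)hex-3-en-1-yl]prop-2-en-1-ol, via Grignard reagent 9 (not isolated), via magnesium chelate 10 (not isolated)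
Conditions: Mg, THF; 8 pre-treated with EtMgBr; CuI (cat.), THF/Et2O, −10 → 25 °C; iodine, −40 → 0 °C
Reagents that add atoms: iodine [I][I]
Why: Copper-catalysed anti-carbomagnesiation of the propargylic alkoxide places the chain on C4 and magnesium on C5 within a five-membered O–Mg chelate, and iodinolysis with retention gives the alkene with C15 cis to iodine (C3 trans to the future C6).

Step 5
Reactants: 11 (2Z)-3-iodo-2-[(3E)-4-methyl-6-(PMB-oxy)hex-3-en-1-yl]prop-2-en-1-ol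
Product: 12 tert-butyl({(2Z)-3-iodo-2-[(3E)-4-methyl-6-(PMB-oxy)hex-3-en-1-yl]prop-2-en-1-yl}oxy)dimethylsilane
Conditions: TBSCl, imidazole, DMF, 0 → 25 °C
Reagents that add atoms: tert-butyldimethylsilyl chloride CC(C)(C)[Si](C)(C)Cl
Why: Standard silylation of the primary allylic alcohol (C15–OH) protects it for the lithiation that follows.

Step 6
Reactants: 12 tert-butyl({(2Z)-3-iodo-2-[(3E)-4-methyl-6-(PMB-oxy)hex-3-en-1-yl]prop-2-en-1-yl}oxy)dimethylsilane
Product: 14 (2Z,6E)-3-[(TBS-oxy)methyl]-7-methyl-9-(PMB-oxy)nona-2,6-dienal, via alkenyllithium 13 (not isolated)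
Conditions: t-BuLi, Et2O, −78 °C; DMF; aq. NH4Cl
Reagents that add atoms: N,N-dimethylformamide CN(C)C=O
Why: Iodine–lithium exchange and formylation both proceed with retention of alkene geometry, and at −78 °C the 1,4 O-to-C silyl shift of the cis-silyloxymethyl alkenyllithium is slow.

Step 7
Reactants: 15 prop-2-ynoic acid; 16 2-(trimethylsilyl)ethanol
Product: 17 TMSE prop-2-ynoate
Conditions: DCC, DMAP (cat.), CH2Cl2, 0 °C
Reagents that add atoms: none
Why: Steglich esterification gives the propiolate with a fluoride-labile ester group that can later be removed without hydrolysis.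

Step 8
Reactants: 14 (2Z,6E)-3-[(TBS-oxy)methyl]-7-methyl-9-(PMB-oxy)nona-2,6-dienal; 17 TMSE prop-2-ynoate
Product: 19 TMSE (4R,5Z,9E)-4-hydroxy-6-[(TBS-oxy)methyl]-10-methyl-12-(PMB-oxy)dodeca-5,9-dien-2-ynoate, via methylzinc alkynylide 18 (not isolated)
Conditions: (S,S)-ProPhenol (cat.), Ph3PO (cat.), Me2Zn, PhMe, 4 °C
Reagents that add atoms: none
Why: Catalytic asymmetric alkynylation of the enal by the dinuclear zinc–ProPhenol complex adds the zinc alkynylide to one carbonyl face and sets C6 (4R in the chain name), the only stereocentre introduced by a chiral reagent.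

Step 9
Reactants: 19 TMSE (4R,5Z,9E)-4-hydroxy-6-[(TBS-oxy)methyl]-10-methyl-12-(PMB-oxy)dodeca-5,9-dien-2-ynoate
Product: 20 TMSE (4R,5Z,9E)-4-(TBS-oxy)-6-[(TBS-oxy)methyl]-10-methyl-12-(PMB-oxy)dodeca-5,9-dien-2-ynoate
Conditions: TBSOTf, 2,6-lutidine, CH2Cl2, −78 °C
Reagents that add atoms: tert-butyldimethylsilyl trifluoromethanesulfonate CC(C)(C)[Si](C)(C)OS(=O)(=O)C(F)(F)F
Why: Silylation under weakly basic, cold conditions protects the C6 carbinol without base-induced isomerisation of the γ-hydroxy ynoate, and the bulky silyloxy group later steers both ring-forming events.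

Step 10
Reactants: 20 TMSE (4R,5Z,9E)-4-(TBS-oxy)-6-[(TBS-oxy)methyl]-10-methyl-12-(PMB-oxy)dodeca-5,9-dien-2-ynoate
Product: 22 TMSE (2Z,4R,5Z,9E)-2-(hydroxymethyl)-4-(TBS-oxy)-6-[(TBS-oxy)methyl]-10-methyl-12-(PMB-oxy)dodeca-2,5,9-trienoate, via alumino enoate 21 (not isolated)
Conditions: DIBAL-H, NMO, THF, 0 °C; CH2O (from paraformaldehyde), 0 → 25 °C
Reagents that add atoms: formaldehyde C=O
Why: Syn-hydroalumination of the ynoate by the DIBAL-H–NMO complex gives the α-alumino enoate, which adds to formaldehyde with retention (vinylalumination, a Baylis–Hillman-type adduct made from the alkyne) and leaves the ester and silyl ethers untouched.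

Step 11
Reactants: 22 TMSE (2Z,4R,5Z,9E)-2-(hydroxymethyl)-4-(TBS-oxy)-6-[(TBS-oxy)methyl]-10-methyl-12-(PMB-oxy)dodeca-2,5,9-trienoate
Product: 23 TMSE (2E,4R,5Z,9E)-2-(bromomethyl)-4-(TBS-oxy)-6-[(TBS-oxy)methyl]-10-methyl-12-(PMB-oxy)dodeca-2,5,9-trienoate
Conditions: CBr4, PPh3, CH2Cl2, −20 → 0 °C
Reagents that add atoms: carbon tetrabromide BrC(Br)(Br)Br
Why: Appel bromination converts the primary allylic alcohol into the 2-(bromomethyl)enoate, the precursor of the allyl-metal nucleophile.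

Step 12
Reactants: 23 TMSE (2E,4R,5Z,9E)-2-(bromomethyl)-4-(TBS-oxy)-6-[(TBS-oxy)methyl]-10-methyl-12-(PMB-oxy)dodeca-2,5,9-trienoate
Product: 24 TMSE (2E,4R,5Z,9E)-2-(bromomethyl)-4-(TBS-oxy)-6-[(TBS-oxy)methyl]-12-hydroxy-10-methyldodeca-2,5,9-trienoate
Conditions: DDQ, CH2Cl2/pH 7 buffer, 0 °C
Reagents that add atoms: none
Why: Oxidative cleavage of the electron-rich benzylic ether by DDQ frees the C8 alcohol without touching the silyl ethers, the allylic bromide or the ester.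

Step 13
Reactants: 24 TMSE (2E,4R,5Z,9E)-2-(bromomethyl)-4-(TBS-oxy)-6-[(TBS-oxy)methyl]-12-hydroxy-10-methyldodeca-2,5,9-trienoate
Product: 25 TMSE (2E,4R,5Z,9E)-2-(bromomethyl)-4-(TBS-oxy)-6-[(TBS-oxy)methyl]-10-methyl-12-oxododeca-2,5,9-trienoate
Conditions: Dess–Martin periodinane, NaHCO3, CH2Cl2, 0 °C; used crude
Reagents that add atoms: none
Why: Dess–Martin oxidation under buffered, non-basic conditions gives the β,γ-unsaturated aldehyde without migration of C1=C10 into conjugation.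

Step 14
Reactants: 25 TMSE (2E,4R,5Z,9E)-2-(bromomethyl)-4-(TBS-oxy)-6-[(TBS-oxy)methyl]-10-methyl-12-oxododeca-2,5,9-trienoate
Product: 28 TMSE (5R,6R,7R,8S,10S)-6,15-bis(TBS-oxy)-8-hydroxyelema-1,3,11(13)-trien-12-oate, via allylchromium dichloride 26 (not isolated), via germacradienol 27 (not isolated)
Conditions: CrCl2, THF, 25 °C, slow addition (2 mM); aq. NH4Cl work-up; crude in PhMe, 110 °C
Reagents that add atoms: none
Why: CrCl2 reduces the allylic bromide to a 2-(alkoxycarbonyl)allylchromium species of trivalent chromium that adds through its γ-carbon C7 to the C8 aldehyde (intramolecular Nozaki–Hiyama allylation, the reaction type used to close germacrane rings from ω-formyl 2-(bromomethyl)enoates), and the (E,E)-cyclodeca-1(10),4-diene so formed undergoes the germacrene-to-elemene Cope rearrangement on warming. The ten-membered ring closes in a 10-exo-trig mode at the carbonyl through a Zimmerman–Traxler array; the six-membered ring then closes transannularly by the [3,3] shift through a chair transition state, which makes C5–C10 and cuts the C2–C3 tether to unveil the vinyl and 3-silyloxyprop-1-en-2-yl groups. C7 is controlled by C6: 1,3-allylic strain holds H6 in the plane of the C7=C11 unit, so the aldehyde, delivered by the arm attached at C5, should bond anti to the silyloxy group, and C8 should take the 7,8-anti relation because C6, C9, C11 and O8 all sit outward on the closing ring (H7 anti to H8). C5 is controlled in the same way (H6 eclipses C4=C5 on the C15 side, C10 arrives from the C7 side, anti to O6), and C10 follows from the E geometry of C1=C10 in the chair (C9 equatorial, methyl axial and trans to H5). The step needs ring closure to win over oligomerisation, over lactonisation of the C8 alkoxide onto C12 and over enolisation of the β,γ-unsaturated aldehyde. High dilution, the neutral chromium medium and the strain of the ten-membered diene, which drives the Cope step to the all-equatorial cyclohexane, are expected to secure this.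

Step 15
Reactants: 29 ethyl 2-(hydroxymethyl)prop-2-enoate
Product: 30 ethyl 2-[(TBS-oxy)methyl]prop-2-enoate
Conditions: TBSCl, imidazole, DMF, 0 → 25 °C
Reagents that add atoms: tert-butyldimethylsilyl chloride CC(C)(C)[Si](C)(C)Cl
Why: Standard silylation of the primary allylic alcohol protects the side-chain hydroxyl for the esterification.

Step 16
Reactants: 30 ethyl 2-[(TBS-oxy)methyl]prop-2-enoate
Product: 31 2-[(TBS-oxy)methyl]prop-2-enoic acid
Conditions: LiOH, THF/H2O, 0 → 25 °C; aq. HCl to pH 4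
Reagents that add atoms: lithium hydroxide [Li+].[OH-]
Why: Saponification of the unhindered ethyl ester gives the acid, and the primary silyl ether is stable to aqueous hydroxide.

Step 17
Reactants: 28 TMSE (5R,6R,7R,8S,10S)-6,15-bis(TBS-oxy)-8-hydroxyelema-1,3,11(13)-trien-12-oate; 31 2-[(TBS-oxy)methyl]prop-2-enoic acid
Product: 32 TMSE (5R,6R,7R,8S,10S)-6,15-bis(TBS-oxy)-8-({2-[(TBS-oxy)methyl]prop-2-enoyl}oxy)elema-1,3,11(13)-trien-12-oate
Conditions: DCC, DMAP, CH2Cl2, 0 → 25 °C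
Reagents that add atoms: none
Why: Steglich esterification acylates the only free hydroxyl (equatorial C8–OH) with retention at C8.

Step 18
Reactants: 32 TMSE (5R,6R,7R,8S,10S)-6,15-bis(TBS-oxy)-8-({2-[(TBS-oxy)methyl]prop-2-enoyl}oxy)elema-1,3,11(13)-trien-12-oate
Product: 33 (5R,6R,7S,8S,10S)-6,15-dihydroxy-8-{[2-(hydroxymethyl)prop-2-enoyl]oxy}elema-1,3,11(13)-trien-12-oic acid
Conditions: TASF, DMF, 0 → 25 °C; pH 5 phosphate buffer
Reagents that add atoms: none
Why: Fluoride cleaves the TMSE ester by β-elimination and the silyl ethers by fluorinolysis, with the ester and primary ethers expected to fall before the hindered C6 ether, so that C6–OH is freed only when C12 is a carboxylate that cannot lactonise; buffered work-up keeps the γ-hydroxy acid open.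

**Compound list**

1 | but-3-yn-1-ol | C#CCCO | starting material
2 | 1-[(but-3-yn-1-yloxy)methyl]-4-methoxybenzene | C#CCCOCc1ccc(OC)cc1 | intermediate
3 | oxirane | C1CO1 | starting material
4 | dimethyl[(1E)-2-methyl-4-(PMB-oxy)but-1-en-1-yl]alane | COc1ccc(COCC/C(C)=C/[Al](C)C)cc1 | intermediate
5 | lithium butyl(dimethyl)[(1E)-2-methyl-4-(PMB-oxy)but-1-en-1-yl]alanate | COc1ccc(COCC/C(C)=C/[Al-](C)(C)CCCC)cc1.[Li+] | intermediate
6 | (3E)-4-methyl-6-(PMB-oxy)hex-3-en-1-ol | COc1ccc(COCC/C(C)=C/CCO)cc1 | intermediate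
7 | 1-({[(3E)-6-bromo-3-methylhex-3-en-1-yl]oxy}methyl)-4-methoxybenzene | COc1ccc(COCC/C(C)=C/CCBr)cc1 | intermediate
8 | prop-2-yn-1-ol | C#CCO | starting material
9 | [(3E)-4-methyl-6-(PMB-oxy)hex-3-en-1-yl]magnesium bromide | COc1ccc(COCC/C(C)=C/CC[Mg]Br)cc1 | intermediate
10 | five-membered alkenylmagnesium alkoxide chelate (Mg bonded to C5 and to the C15 oxygen; C4 carries the (3E)-4-methyl-6-(PMB-oxy)hex-3-en-1-yl chain) | COc1ccc(COCC/C(C)=C/CCC2=C[Mg]OC2)cc1 | intermediate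
11 | (2Z)-3-iodo-2-[(3E)-4-methyl-6-(PMB-oxy)hex-3-en-1-yl]prop-2-en-1-ol | COc1ccc(COCC/C(C)=C/CC/C(CO)=C/I)cc1 | intermediate
12 | tert-butyl({(2Z)-3-iodo-2-[(3E)-4-methyl-6-(PMB-oxy)hex-3-en-1-yl]prop-2-en-1-yl}oxy)dimethylsilane | COc1ccc(COCC/C(C)=C/CC/C(CO[Si](C)(C)C(C)(C)C)=C/I)cc1 | intermediate
13 | {(1Z)-3-(TBS-oxy)-2-[(3E)-4-methyl-6-(PMB-oxy)hex-3-en-1-yl]prop-1-en-1-yl}lithium | COc1ccc(COCC/C(C)=C/CC/C(CO[Si](C)(C)C(C)(C)C)=C/[Li])cc1 | intermediate
14 | (2Z,6E)-3-[(TBS-oxy)methyl]-7-methyl-9-(PMB-oxy)nona-2,6-dienal | COc1ccc(COCC/C(C)=C/CC/C(CO[Si](C)(C)C(C)(C)C)=C/C=O)cc1 | intermediate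
15 | prop-2-ynoic acid | C#CC(=O)O | starting material
16 | 2-(trimethylsilyl)ethanol | C[Si](C)(C)CCO | starting material
17 | TMSE prop-2-ynoate | C#CC(=O)OCC[Si](C)(C)C | intermediate
18 | methyl[3-oxo-3-(TMSE-oxy)prop-1-yn-1-yl]zinc | C[Zn]C#CC(=O)OCC[Si](C)(C)C | intermediate
19 | TMSE (4R,5Z,9E)-4-hydroxy-6-[(TBS-oxy)methyl]-10-methyl-12-(PMB-oxy)dodeca-5,9-dien-2-ynoate | COc1ccc(COCC/C(C)=C/CC/C(CO[Si](C)(C)C(C)(C)C)=C/[C@@H](O)C#CC(=O)OCC[Si](C)(C)C)cc1 | intermediate
20 | TMSE (4R,5Z,9E)-4-(TBS-oxy)-6-[(TBS-oxy)methyl]-10-methyl-12-(PMB-oxy)dodeca-5,9-dien-2-ynoate | COc1ccc(COCC/C(C)=C/CC/C(CO[Si](C)(C)C(C)(C)C)=C/[C@@H](O[Si](C)(C)C(C)(C)C)C#CC(=O)OCC[Si](C)(C)C)cc1 | intermediate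
21 | TMSE (2E,4R,5Z,9E)-2-(diisobutylalumanyl)-4-(TBS-oxy)-6-[(TBS-oxy)methyl]-10-methyl-12-(PMB-oxy)dodeca-2,5,9-trienoate | COc1ccc(COCC/C(C)=C/CC/C(CO[Si](C)(C)C(C)(C)C)=C/[C@@H](O[Si](C)(C)C(C)(C)C)/C=C(/[Al](CC(C)C)CC(C)C)C(=O)OCC[Si](C)(C)C)cc1 | intermediate
22 | TMSE (2Z,4R,5Z,9E)-2-(hydroxymethyl)-4-(TBS-oxy)-6-[(TBS-oxy)methyl]-10-methyl-12-(PMB-oxy)dodeca-2,5,9-trienoate | COc1ccc(COCC/C(C)=C/CC/C(CO[Si](C)(C)C(C)(C)C)=C/[C@@H](O[Si](C)(C)C(C)(C)C)/C=C(/CO)C(=O)OCC[Si](C)(C)C)cc1 | intermediate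
23 | TMSE (2E,4R,5Z,9E)-2-(bromomethyl)-4-(TBS-oxy)-6-[(TBS-oxy)methyl]-10-methyl-12-(PMB-oxy)dodeca-2,5,9-trienoate | COc1ccc(COCC/C(C)=C/CC/C(CO[Si](C)(C)C(C)(C)C)=C/[C@@H](O[Si](C)(C)C(C)(C)C)/C=C(/CBr)C(=O)OCC[Si](C)(C)C)cc1 | intermediate
24 | TMSE (2E,4R,5Z,9E)-2-(bromomethyl)-4-(TBS-oxy)-6-[(TBS-oxy)methyl]-12-hydroxy-10-methyldodeca-2,5,9-trienoate | OCC/C(C)=C/CC/C(CO[Si](C)(C)C(C)(C)C)=C/[C@@H](O[Si](C)(C)C(C)(C)C)/C=C(/CBr)C(=O)OCC[Si](C)(C)C | intermediate
25 | TMSE (2E,4R,5Z,9E)-2-(bromomethyl)-4-(TBS-oxy)-6-[(TBS-oxy)methyl]-10-methyl-12-oxododeca-2,5,9-trienoate | O=CC/C(C)=C/CC/C(CO[Si](C)(C)C(C)(C)C)=C/[C@@H](O[Si](C)(C)C(C)(C)C)/C=C(/CBr)C(=O)OCC[Si](C)(C)C | intermediate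
26 | TMSE (2E,4R,5Z,9E)-2-[(dichlorochromio)methyl]-4-(TBS-oxy)-6-[(TBS-oxy)methyl]-10-methyl-12-oxododeca-2,5,9-trienoate | O=CC/C(C)=C/CC/C(CO[Si](C)(C)C(C)(C)C)=C/[C@@H](O[Si](C)(C)C(C)(C)C)/C=C(/C[Cr](Cl)Cl)C(=O)OCC[Si](C)(C)C | intermediate
27 | TMSE (1(10)E,4Z,6R,7R,8S)-6,15-bis(TBS-oxy)-8-hydroxygermacra-1(10),4,11(13)-trien-12-oate | O[C@H]1C/C(C)=C/CC/C(CO[Si](C)(C)C(C)(C)C)=C/[C@@H](O[Si](C)(C)C(C)(C)C)[C@@H]1C(=C)C(=O)OCC[Si](C)(C)C | intermediate
28 | TMSE (5R,6R,7R,8S,10S)-6,15-bis(TBS-oxy)-8-hydroxyelema-1,3,11(13)-trien-12-oate | C=C[C@]1(C)C[C@H](O)[C@@H](C(=C)C(=O)OCC[Si](C)(C)C)[C@H](O[Si](C)(C)C(C)(C)C)[C@H]1C(=C)CO[Si](C)(C)C(C)(C)C | intermediate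
29 | ethyl 2-(hydroxymethyl)prop-2-enoate | C=C(CO)C(=O)OCC | starting material
30 | ethyl 2-[(TBS-oxy)methyl]prop-2-enoate | C=C(CO[Si](C)(C)C(C)(C)C)C(=O)OCC | intermediate
31 | 2-[(TBS-oxy)methyl]prop-2-enoic acid | C=C(CO[Si](C)(C)C(C)(C)C)C(=O)O | intermediate
32 | TMSE (5R,6R,7R,8S,10S)-6,15-bis(TBS-oxy)-8-({2-[(TBS-oxy)methyl]prop-2-enoyl}oxy)elema-1,3,11(13)-trien-12-oate | C=C[C@]1(C)C[C@H](OC(=O)C(=C)CO[Si](C)(C)C(C)(C)C)[C@@H](C(=C)C(=O)OCC[Si](C)(C)C)[C@H](O[Si](C)(C)C(C)(C)C)[C@H]1C(=C)CO[Si](C)(C)C(C)(C)C | intermediate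
33 | (5R,6R,7S,8S,10S)-6,15-dihydroxy-8-{[2-(hydroxymethyl)prop-2-enoyl]oxy}elema-1,3,11(13)-trien-12-oic acid | C=C[C@]1(C)C[C@H](OC(=O)C(=C)CO)[C@@H](C(=C)C(=O)O)[C@H](O)[C@H]1C(=C)CO | target

**Step count and risks**

Total step count: 18. Longest linear sequence: 15 steps (steps 1–6, 8–14, 17 and 18).

Steps most likely to fail:

Step 14. The closure may give oligomers instead of the ten-membered ring, the C1=C10 double bond may migrate into conjugation with the aldehyde before addition, the equilibrating allylchromium may add with poor facial selectivity at C7/C8, or the C8 alkoxide may lactonise onto C12. The fallback replaces the open Barbier-type addition by a thermal allylboration with a configurationally fixed reagent. Setting out from bromo alcohol 24, copper-catalysed borylation (B2pin2, CuCl cat., KOAc, DMF) should give the hydroxy allylboronate F1, and Dess–Martin oxidation the formyl allylboronate F2. Heated at high dilution (PhMe, 110 °C), F2 should cyclise through a chair transition state (C6 trans to the CH2B group on C7=C11, hence 7,8-anti) and undergo the Cope rearrangement in the same flask to the pinacol borate F3. Triethanolamine work-up returns the route at 28.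

Step 10. Conjugate hydroalumination may be accompanied by reduction of the ester, or the aluminium reagent may fail to add cleanly to formaldehyde. The fallback brings in the hydroxymethyl group by cross-coupling. From ynoate 20, palladium-catalysed syn-hydrostannation (Bu3SnH, Pd(PPh3)4 cat., THF) should give the α-stannyl enoate F4, and iododestannylation (iodine, CH2Cl2, 0 °C) the α-iodo enoate F5. Stille coupling with (tributylstannyl)methanol (Pd2(dba)3, AsPh3, NMP) returns the route at 22 with the same alkene geometry.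

Step 4. The Grignard reagent may be consumed by deprotonation of the alkyne or by Wurtz coupling, and the anti-addition may be incomplete. The fallback builds the C4=C5 alkene by conjugate addition to an ynoate. Propargyl alcohol 8 is silylated (TBSCl, imidazole) to tert-butyldimethyl(prop-2-yn-1-yloxy)silane F6 and carboxylated (n-BuLi; ClCO2Et) to ethyl 4-(TBS-oxy)but-2-ynoate F7. The organocopper reagent made from Grignard reagent 9 (CuBr·SMe2, THF, −78 °C) should add syn to F7 to give the Z-enoate F8 with the chain trans to the ester. DIBAL-H reduction should give the allylic alcohol F9, and MnO2 oxidation returns the route at enal 14, so that steps 5 and 6 are not needed.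

Further compounds
F1 | step 14 | TMSE (2Z,4R,5Z,9E)-4-(TBS-oxy)-6-[(TBS-oxy)methyl]-12-hydroxy-10-methyl-2-[(4,4,5,5-tetramethyl-1,3,2-dioxaborolan-2-yl)methyl]dodeca-2,5,9-trienoate | OCC/C(C)=C/CC/C(CO[Si](C)(C)C(C)(C)C)=C/[C@@H](O[Si](C)(C)C(C)(C)C)/C=C(/CB1OC(C)(C)C(C)(C)O1)C(=O)OCC[Si](C)(C)C
F2 | step 14 | TMSE (2Z,4R,5Z,9E)-4-(TBS-oxy)-6-[(TBS-oxy)methyl]-10-methyl-12-oxo-2-[(4,4,5,5-tetramethyl-1,3,2-dioxaborolan-2-yl)methyl]dodeca-2,5,9-trienoate | O=CC/C(C)=C/CC/C(CO[Si](C)(C)C(C)(C)C)=C/[C@@H](O[Si](C)(C)C(C)(C)C)/C=C(/CB1OC(C)(C)C(C)(C)O1)C(=O)OCC[Si](C)(C)C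
F3 | step 14 | TMSE (5R,6R,7R,8S,10S)-6,15-bis(TBS-oxy)-8-[(4,4,5,5-tetramethyl-1,3,2-dioxaborolan-2-yl)oxy]elema-1,3,11(13)-trien-12-oate | C=C[C@]1(C)C[C@H](OB2OC(C)(C)C(C)(C)O2)[C@@H](C(=C)C(=O)OCC[Si](C)(C)C)[C@H](O[Si](C)(C)C(C)(C)C)[C@H]1C(=C)CO[Si](C)(C)C(C)(C)C
F4 | step 10 | TMSE (2E,4R,5Z,9E)-4-(TBS-oxy)-6-[(TBS-oxy)methyl]-10-methyl-12-(PMB-oxy)-2-(tributylstannyl)dodeca-2,5,9-trienoate | COc1ccc(COCC/C(C)=C/CC/C(CO[Si](C)(C)C(C)(C)C)=C/[C@@H](O[Si](C)(C)C(C)(C)C)/C=C(/[Sn](CCCC)(CCCC)CCCC)C(=O)OCC[Si](C)(C)C)cc1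
F5 | step 10 | TMSE (2E,4R,5Z,9E)-2-iodo-4-(TBS-oxy)-6-[(TBS-oxy)methyl]-10-methyl-12-(PMB-oxy)dodeca-2,5,9-trienoate | COc1ccc(COCC/C(C)=C/CC/C(CO[Si](C)(C)C(C)(C)C)=C/[C@@H](O[Si](C)(C)C(C)(C)C)/C=C(/I)C(=O)OCC[Si](C)(C)C)cc1
F6 | step 4 | tert-butyldimethyl(prop-2-yn-1-yloxy)silane | C#CCO[Si](C)(C)C(C)(C)C
F7 | step 4 | ethyl 4-(TBS-oxy)but-2-ynoate | CCOC(=O)C#CCO[Si](C)(C)C(C)(C)C
F8 | step 4 | ethyl (2Z,6E)-3-[(TBS-oxy)methyl]-7-methyl-9-(PMB-oxy)nona-2,6-dienoate | COc1ccc(COCC/C(C)=C/CC/C(CO[Si](C)(C)C(C)(C)C)=C/C(=O)OCC)cc1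
F9 | step 4 | (2Z,6E)-3-[(TBS-oxy)methyl]-7-methyl-9-(PMB-oxy)nona-2,6-dien-1-ol | COc1ccc(COCC/C(C)=C/CC/C(CO[Si](C)(C)C(C)(C)C)=C/CO)cc1
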